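**Retrosynthetic overview**
1. The last operation is acidolysis of a tert-butyl ester on the ring B carboxyl group, the only protecting group in the route.
2. Key cut: the ring B aryl C4–O bond of the depside is formed, not the usual acyl C–O bond (acid plus phenol). This is an oxidative copper-catalysed O-arylation (Chan–Lam) of the hindered ring A acid by a ring B boronic acid.
3. The boronic acid comes from sterically governed iridium-catalysed C–H borylation at the one open position of tert-butyl 2-methoxy-6-pentylbenzoate. No phenol is ever made or protected.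
4. Both side chains come from lateral dianion alkylation of two commercial o-toluic acids: iodoethane for the propyl chain and 1-iodobutane for the pentyl chain.
5. No ring is formed. Rings A and B are bought intact and joined in step 5.

Assumption: the SMILES holds no stereocentre and no stereogenic double bond, so the target is achiral and no stereocontrol is needed.

**Route**

Step 1
Reactants: 1 2,4-dimethoxy-6-methylbenzoic acid
Product: 4 2,4-dimethoxy-6-propylbenzoic acid, via dilithio dianion 2 (not isolated), via lithium carboxylate 3 (not isolated)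
Conditions: LiN(iPr)2 (2.2 equiv, commercial solution), THF, −78 °C, 1 h; iodoethane (1.3 equiv), −78 °C → rt; 1 M HCl work-up
Reagents that add atoms: iodoethane, CCI
Why: Lateral (benzylic) lithiation of an o-toluic acid, in which the lithium carboxylate stabilises the benzylic carbanion that an amide base forms as the thermodynamic site, and the soft carbon of 2 undergoes SN2 alkylation with the primary iodide much faster than the carboxylate oxygen; no stereocentre is formed.

Step 2
Reactants: 5 2-methoxy-6-methylbenzoic acid
Product: 8 2-methoxy-6-pentylbenzoic acid, via dilithio dianion 6 (not isolated), via lithium carboxylate 7 (not isolated)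
Conditions: LiN(iPr)2 (2.2 equiv, commercial solution), THF, −78 °C, 1 h; 1-iodobutane (1.3 equiv), −78 °C → rt; 1 M HCl work-up
Reagents that add atoms: 1-iodobutane, CCCCI
Why: The same lateral lithiation and SN2 alkylation of an o-toluic acid dianion, with four carbons added to the benzylic carbon to give the pentyl chain; no stereocentre is formed.

Step 3
Reactants: 8 2-methoxy-6-pentylbenzoic acid
Product: 9 tert-butyl 2-methoxy-6-pentylbenzoate
Conditions: Cl3CC(=NH)OtBu (2 equiv), BF3·OEt2 (5 mol %), CH2Cl2/cyclohexane, 0 °C → rt
Reagents that add atoms: tert-butyl 2,2,2-trichloroacetimidate, CC(C)(C)OC(=N)C(Cl)(Cl)Cl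
Why: Alkylative esterification with a trichloroacetimidate, in which a tert-butyl cation equivalent is delivered to the carboxyl oxygen, so the di-ortho-substituted acyl carbon never has to be attacked.

Step 4
Reactants: 9 tert-butyl 2-methoxy-6-pentylbenzoate
Product: 11 [4-(tert-butoxycarbonyl)-3-methoxy-5-pentylphenyl]boronic acid, via pinacol boronate 10 (not isolated)
Conditions: [Ir(OMe)(cod)]2 (1.5 mol %), 4,4'-di-tert-butyl-2,2'-bipyridine (3 mol %), B2pin2 (1.0 equiv), THF, 80 °C, 16 h; evaporate volatiles; NaIO4 (3 equiv), NH4OAc (3 equiv), acetone/H2O 1:1, rt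
Reagents that add atoms: bis(pinacolato)diboron, CC1(C)OB(OC1(C)C)B1OC(C)(C)C(C)(C)O1; water, O
Why: Iridium-catalysed aromatic C–H borylation under steric control, where C4–H is the only ring C–H without an ortho substituent and both positions ortho to the ester are blocked, followed by hydrolysis of the pinacol ester that is driven by periodate glycol cleavage of the released pinacol under a near-neutral buffer that spares the tert-butyl ester.

Step 5
Reactants: 4 2,4-dimethoxy-6-propylbenzoic acid; 11 [4-(tert-butoxycarbonyl)-3-methoxy-5-pentylphenyl]boronic acid (1.5 equiv)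
Product: 12 tert-butyl 4-[(2,4-dimethoxy-6-propylbenzoyl)oxy]-2-methoxy-6-pentylbenzoate
Conditions: Cu(OTf)2 (0.4 equiv), urea (2 equiv), 4 Å MS, EtOAc, air, 60 °C
Reagents that add atoms: none
Why: Chan–Lam oxidative O-arylation of a carboxylic acid, in which the ortho-unsubstituted boronic acid transmetalates to a divalent copper carboxylate, air raises it to trivalent copper and C–O reductive elimination makes the aryl–oxygen bond, so no nucleophile has to reach the hindered acyl carbon of 4, triflate cannot compete as acetate would, and urea buffers the TfOH that could harm the tert-butyl ester.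

Step 6
Reactants: 12 tert-butyl 4-[(2,4-dimethoxy-6-propylbenzoyl)oxy]-2-methoxy-6-pentylbenzoate
Product: 13 4-[(2,4-dimethoxy-6-propylbenzoyl)oxy]-2-methoxy-6-pentylbenzoic acid (target)
Conditions: TFA/CH2Cl2 1:4, 0 °C → rt, 2 h
Reagents that add atoms: none
Why: Acidolysis of a tert-butyl ester by alkyl–oxygen ionisation with loss of isobutene, a pathway closed to the aryl ester and the methyl ethers, so the depside link and all three methoxy groups remain.

**Compound list**
1 | 2,4-dimethoxy-6-methylbenzoic acid | Cc1cc(OC)cc(OC)c1C(=O)O | starting material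
2 | dilithio dianion of 1 (benzylic lithium, lithium carboxylate) | [Li]Cc1cc(OC)cc(OC)c1C(=O)O[Li] | intermediate
3 | lithium 2,4-dimethoxy-6-propylbenzoate | CCCc1cc(OC)cc(OC)c1C(=O)O[Li] | intermediate
4 | 2,4-dimethoxy-6-propylbenzoic acid | CCCc1cc(OC)cc(OC)c1C(=O)O | intermediate
5 | 2-methoxy-6-methylbenzoic acid | Cc1cccc(OC)c1C(=O)O | starting material
6 | dilithio dianion of 5 (benzylic lithium, lithium carboxylate) | [Li]Cc1cccc(OC)c1C(=O)O[Li] | intermediate
7 | lithium 2-methoxy-6-pentylbenzoate | CCCCCc1cccc(OC)c1C(=O)O[Li] | intermediate
8 | 2-methoxy-6-pentylbenzoic acid | CCCCCc1cccc(OC)c1C(=O)O | intermediate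
9 | tert-butyl 2-methoxy-6-pentylbenzoate | CCCCCc1cccc(OC)c1C(=O)OC(C)(C)C | intermediate
10 | tert-butyl 2-methoxy-6-pentyl-4-(4,4,5,5-tetramethyl-1,3,2-dioxaborolan-2-yl)benzoate | CCCCCc1cc(B2OC(C)(C)C(C)(C)O2)cc(OC)c1C(=O)OC(C)(C)C | intermediate
11 | [4-(tert-butoxycarbonyl)-3-methoxy-5-pentylphenyl]boronic acid | CCCCCc1cc(B(O)O)cc(OC)c1C(=O)OC(C)(C)C | intermediate
12 | tert-butyl 4-[(2,4-dimethoxy-6-propylbenzoyl)oxy]-2-methoxy-6-pentylbenzoate | CCCCCc1cc(OC(=O)c2c(CCC)cc(OC)cc2OC)cc(OC)c1C(=O)OC(C)(C)C | intermediate
13 | 4-[(2,4-dimethoxy-6-propylbenzoyl)oxy]-2-methoxy-6-pentylbenzoic acid | CCCCCc1cc(OC(=O)c2c(CCC)cc(OC)cc2OC)cc(OC)c1C(=O)O | target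

**Totals**
Total step count: 6.
Longest linear sequence: 5 (steps 2, 3, 4, 5, 6, from 5).

**Three steps most likely to fail**

Step 5 (Chan–Lam coupling). The risks are protodeboronation, oxidation of 11 to the phenol, sluggish coupling of the electron-rich carboxylate, and acid damage to the tert-butyl ester. The fallback sets out from 11 and comes back at 12. The C–B bond of 11 is oxidised with 30 % H2O2 in THF/aqueous NaHCO3 at 0 °C to tert-butyl 4-hydroxy-2-methoxy-6-pentylbenzoate F1. The acyl C–O bond is then made instead of the aryl C–O bond, by Steglich esterification of 4 with this phenol (DCC, catalytic DMAP, CH2Cl2, rt), which gives 12.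

Step 4 (borylation and release of the boronic acid). The borylation itself is the smaller risk. The larger one is freeing and isolating a boronic acid beside an acid-sensitive ester, through incomplete pinacol cleavage, boroxine mixtures or loss on silica. The fallback sets out from 10, now isolated through a short silica plug, and comes back at 12, by-passing 11. Aqueous KHF2 in MeOH at rt converts 10 into potassium [4-(tert-butoxycarbonyl)-3-methoxy-5-pentylphenyl]trifluoroborate F2, which is purified by precipitation from acetone/ether. This crystalline salt is coupled with 4 under catalytic CuBr and DMAP, 4 Å MS, O2, MeCN, 60 °C. This is the slow-release trifluoroborate form of the oxidative coupling, and it gives 12.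

Step 1 (dianion ethylation). The risks are incomplete conversion, competing ring lithiation between the two methoxy groups, and the difficult separation of the two acids 1 and 4. The fallback sets out from 1, through dianion 2 made as in step 1, and comes back at 4.
- Dianion 2 is trapped with acetaldehyde, a far faster electrophile, to give racemic 2-(2-hydroxypropyl)-4,6-dimethoxybenzoic acid F3.
- This closes on acidic work-up (or with catalytic TsOH in toluene) to racemic 6,8-dimethoxy-3-methyl-3,4-dihydroisochromen-1-one F4, a neutral lactone that is easily washed free of unreacted 1.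
- KOtBu in THF opens the lactone by E1cB elimination at the benzylic position to (E)-2,4-dimethoxy-6-(prop-1-en-1-yl)benzoic acid F5.
- H2 over Pd/C in EtOAc saturates the alkene to 4, which removes the transient stereocentre.

**Further compounds**
F1 | step 5 | tert-butyl 4-hydroxy-2-methoxy-6-pentylbenzoate | CCCCCc1cc(O)cc(OC)c1C(=O)OC(C)(C)C
F2 | step 4 | potassium [4-(tert-butoxycarbonyl)-3-methoxy-5-pentylphenyl]trifluoroborate | CCCCCc1cc([B-](F)(F)F)cc(OC)c1C(=O)OC(C)(C)C.[K+]
F3 | step 1 | 2-(2-hydroxypropyl)-4,6-dimethoxybenzoic acid (racemic) | CC(O)Cc1cc(OC)cc(OC)c1C(=O)O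
F4 | step 1 | 6,8-dimethoxy-3-methyl-3,4-dihydroisochromen-1-one (racemic) | CC1Cc2cc(OC)cc(OC)c2C(=O)O1
F5 | step 1 | (E)-2,4-dimethoxy-6-(prop-1-en-1-yl)benzoic acid | C/C=C/c1cc(OC)cc(OC)c1C(=O)O
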